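## The problem

Compound 28 is a branched profisetinidin tetramer in which a (2R,3S)-catechin unit carries at C8 the C4 of one fisetinidol unit and at C6 the C4 of a second, whose own C6 carries the C4 of a third, so that three rings C hang on arene carbons through doubly benzylic C(sp3)–C(sp2) bonds. Two of these bonds end at catechin carbons flanked by two oxygen substituents, which rules out a chain-building reaction that is sensitive to ortho hindrance or that must choose late between C6 and C8. Of the eleven stereocentres, C2 and C3 of catechin can be bought, and the other nine form three identical triads (2R, 3S and an α-aryl group at C4, which means 2,3-trans-3,4-trans). If a C4 centre is made before C2 and C3 of its own ring, the nearest existing stereocentre is at least four bonds away, so C4 needs catalyst control. Inside a ring C, by contrast, a C4 aryl group already in place can set C3 and C2 by shielding one face of a C2=C3 double bond. The free compound has thirteen phenols and four secondary alcohols and is open to air oxidation, to base-induced epimerisation at C2 through quinone methides and to acid-induced scission of the interflavan bonds, so the phenols must stay masked until a last, neutral step. The feature that invites the key step is that the two chain-ending units have the same ring A (C4a, C5 to C8, C8a and O1, one oxygen at C7, hydrogen elsewhere) and C4 centres of the same sense, so one 2-hydroxyarylboron reagent and one catalyst enantiomer can supply C4a, C8a and O1 to both units at once, provided both C4 atoms are offered as enone β-carbons.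

## Retrosynthesis

**28 ⇒ 27.** The fifteen O–CH2Ph bonds are cut. Benzyl ethers are chosen over esters or silyl ethers because they survive base, organolithium reagents, borane and mild acid, and fall in one neutral reductive step that leaves the interflavan bonds alone. The 3-hydroxyls of the two terminal units in 27 need no protection because nothing follows but this step. The forward reaction must be complete at fifteen sites without hydrogenolysis of the benzylic C2–O1 bonds.

**27 ⇒ 25.** In both terminal rings C the C3–O and C2–H bonds are cut, leading back to the two enol ethers of bis(4H-chromene) 25. Against building C2 and C3 with chiral reagents, this cut lets the existing C4 aryl groups do the work. Four stereocentres disappear and only the two C4 centres remain to be made. The hydroboration must place boron at C3, anti to the C4 aryl group, and the organoborane must survive to oxidation.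

**25 ⇒ 23 + 4 (key disconnection).** In each terminal unit C4–C4a and O1–C2 are cut, which takes the two rings A off as two molecules of boronic acid 4 and leaves bis-enone 23. The neighbouring cut, the interflavan bond itself, would need two enantiopure C4 electrophiles and a regiochemical choice on two arenes. Here the interflavan carbons are already bonded to the core as enone β-carbons, so regiochemistry is decided earlier by where the aldehydes sit. Two rings and two stereocentres are removed, and one reagent, used twice, serves both sites. The forward reaction must select the same enone face at two different sites by catalyst control and go to completion at both.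

**23 ⇒ 22 + 14 ⇒ 20.** The two Cα=Cβ bonds are cut by aldol logic to dialdehyde 22 and two molecules of ketone 14. The two formyl carbons are then cut back to the aryl bromides of 20. Bromine is the placeholder of choice because it is inert in the enone chemistry that precedes it and yields the aldehyde by halogen–lithium exchange.

**20 ⇒ 19 ⇒ 17 ⇒ 15 + 7.** The middle unit is taken apart by the same logic, once. The two 3-O-benzyl groups are removed to diol 19, C3–O and C2–H are cut to enol ether 17, and C4–C4a and O1–C2 are cut to enone 15 and boronic acid 7. The bromine of 7 lands on C6 of the middle unit, exactly where the next enone is needed, so no late halogenation of an oligomer has to be regioselective. This single annulation is also the test of the method before two sites are addressed at once.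

**15 ⇒ 13 + 14; 13 ⇒ 11 ⇒ 10 ⇒ 9 ⇒ 8.** The enone is cut to aldehyde 13 and ketone 14. The formyl group is traced to the iodide of 11, the iodide to 10, the bromide to 9 and the four benzyl ethers to (+)-catechin 8. Electrophilic substitution of ring A goes first to C8, which takes the bromine; C6 takes the iodine. The more reactive carbon–iodine bond then allows C6 to be metalated while C8 keeps its placeholder.

**4 and 7 ⇒ 2 and 5 ⇒ 1.** Each C–B bond is cut to a C–I bond (exchange and borylation on the phenolate), and the halogens are traced to 3-(benzyloxy)phenol 1. The iodine enters ortho to the hydroxyl and para to the ether; the bromine of 5 enters para to the hydroxyl.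

## Roads not taken

Alternative 1: The cut is at the three C3–C4 bonds. Tris(2-hydroxybenzhydrol) A1, in which every future C4 is a diaryl carbinol next to the phenol of its own ring A, would be ionised to three ortho-quinone methides. A chiral 3,3'-disubstituted binaphthol would pass the styryl group of boronate A2 to each methide carbon, giving tris-styryl triphenol A3.
- Merits: all three C4 centres are set in one operation by one catalyst; no transition metal is needed; no aryl group has to insert into a hindered enone; A1 comes from aldehydes and aryl-metal reagents.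
- Weak points: the cations on the catechin-bound carbinols are stabilised by the catechin ring itself, so an uncatalysed, unselective addition competes with the catalyst-bound one. A3 also still lacks O1–C2 and C3–O in all three units. Six more stereocentres must then be set by chiral oxidants next to existing centres (matched and mismatched cases on one molecule), followed by three stereospecific ring closures.
- Comparison: Alternative 1 is better at treating the three units alike, where the chosen plan runs its annulation twice (steps 10 and 15). The chosen plan sets against this that each annulation also closes ring C, and that C2 and C3 then follow from C4 by substrate control in one hydroboration, leaving two steps after the key step.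

Alternative 2: The cut is at C3–O and C4–H of all three fisetinidol units. A borane would add to the three C3=C4 bonds of tris(4-aryl-2H-chromene) A4, boron at C3 and anti to the 2-aryl group, and oxidation would give triol A5.
- Merits: six stereocentres from three by substrate control; a cheap reagent; no free phenol; all units handled together. In its key step it is at least as good as the chosen plan, which needs a rhodium catalyst and two annulation rounds.
- Weak points: the difficulty is moved upstream. Three C2 centres must be set beforehand on flav-3-enes, which are sensitive to acid and air through flavylium formation. The three C4–arene bonds must be made at sp2 carbons against doubly ortho-substituted catechin positions. The alkene to be hydroborated is trisubstituted and carries two aryl groups on one carbon, so it is slow.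
- Comparison: the chosen plan ends with the sister reaction on the more reactive enol ether isomer, and it creates the C4–arene bonds from aldehydes by aldol condensation and conjugate arylation, where hindrance is easier to tolerate.

Alternative 3: The cut is at O1–C2 and C3–C4 of all three units. A chiral phosphoric acid would ionise A1 to the three ortho-quinone methides, and each would take up styryl acetate A6 across O1 and C4, closing three rings C and giving triacetate A7.
- Merits: on paper the shortest road. Nine stereocentres and three rings are formed in one step, and A7 already has the oxidation level of the target. In step count it is clearly ahead of the chosen plan.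
- Weak points: an enol acetate is a weak partner for an ortho-quinone methide. The 3,4-relationship depends on endo/exo control and the 2,3-relationship on a concerted course, which the strongly stabilised cations make doubtful. Three catalyst-controlled events on one chiral substrate multiply any leakage into diastereomers that would be hard to separate at this size.
- Comparison: the chosen plan sets against the brevity a reaction class with direct precedent (chalcone plus 2-hydroxyarylboronic acid) and a separation of tasks: the catalyst sets only C4, and the substrate sets C2 and C3.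

Key step: step 15

Convention: flavan numbering is used; α and β have their proanthocyanidin meaning (in catechin the 2-aryl group is α and the 3-hydroxyl β); "H-4 β" in a 4H-chromene means the same orientation as in the final flavan.

Assumption: (R,R)-2,5-diphenylbicyclo[2.2.2]octa-2,5-diene is taken to direct the aryl group to the Re face of the enone β-carbon (priorities: core aryl > Cα > H), the face needed in steps 10 and 15; if a test on a simple chalcone shows the opposite sense, the (S,S)-ligand is used in both steps with nothing else changed.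

## Route

Step 1
Reactants: 1 3-(benzyloxy)phenol
Product: 2 5-(benzyloxy)-2-iodophenol
Conditions: I2 (1.0 equiv), NaHCO3, THF/H2O 1:1, 0 °C → rt
Reagents that add atoms: iodine, [I][I]
Why: Electrophilic iodination of the phenolate; the carbon ortho to the hydroxyl and para to the benzyloxy group is the most activated unhindered site, as in the analogous iodination of 3-methoxyphenol, while the carbon between the two oxygens is shielded.

Step 2
Reactants: 2 5-(benzyloxy)-2-iodophenol
Product: 4 [4-(benzyloxy)-2-hydroxyphenyl]boronic acid, via lithium 5-(benzyloxy)-2-lithiophenolate 3 (not isolated)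
Conditions: n-BuLi (2.2 equiv), THF, −78 °C; B(OiPr)3, −78 °C → rt; aq HCl to pH 5
Reagents that add atoms: triisopropyl borate, CC(C)OB(OC(C)C)OC(C)C; water, O
Why: Deprotonation followed by iodine–lithium exchange gives the O,C-dilithio species, which the borate traps at carbon; mild acidic hydrolysis frees the boronic acid (halogen–metal exchange/borylation).

Step 3
Reactants: 2 5-(benzyloxy)-2-iodophenol
Product: 5 5-(benzyloxy)-4-bromo-2-iodophenol
Conditions: NBS (1.0 equiv), MeCN, −20 → 0 °C
Reagents that add atoms: N-bromosuccinimide, O=C1CCC(=O)N1Br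
Why: Electrophilic aromatic bromination; the carbon para to the free hydroxyl and ortho to the benzyloxy group is the only activated, unhindered position left.

Step 4
Reactants: 5 5-(benzyloxy)-4-bromo-2-iodophenol
Product: 7 [4-(benzyloxy)-5-bromo-2-hydroxyphenyl]boronic acid, via lithium 5-(benzyloxy)-4-bromo-2-lithiophenolate 6 (not isolated)
Conditions: n-BuLi (2.1 equiv), THF, −90 °C; B(OiPr)3, −90 °C → rt; aq HCl to pH 5
Reagents that add atoms: triisopropyl borate, CC(C)OB(OC(C)C)OC(C)C; water, O
Why: Iodine–lithium exchange is much faster than bromine–lithium exchange at this temperature, so only the carbon–iodine bond is metalated; the bromine is meta to lithium, so no aryne can form, and borylation/hydrolysis follow as in step 2.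

Step 5
Reactants: 8 (+)-catechin
Product: 9 5,7,3',4'-tetra-O-benzylcatechin
Conditions: BnBr (4.2 equiv), K2CO3, DMF, 0 °C → rt
Reagents that add atoms: benzyl bromide, BrCc1ccccc1
Why: Fourfold Williamson ether synthesis; carbonate deprotonates the four phenols but not the secondary 3-hydroxyl, and the weak base avoids epimerisation at C2.

Step 6
Reactants: 9 5,7,3',4'-tetra-O-benzylcatechin
Product: 10 8-bromo-5,7,3',4'-tetra-O-benzylcatechin
Conditions: NBS (1.05 equiv), CH2Cl2, −78 °C → rt
Reagents that add atoms: N-bromosuccinimide, O=C1CCC(=O)N1Br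
Why: Electrophilic aromatic bromination of the phloroglucinol-type ring A, for which C8 is the established first site of attack in this compound.

Step 7
Reactants: 10 8-bromo-5,7,3',4'-tetra-O-benzylcatechin
Product: 11 8-bromo-6-iodo-5,7,3',4'-tetra-O-benzylcatechin
Conditions: NIS (1.2 equiv), CF3CO2H (cat.), CH2Cl2/MeCN, 0 °C → rt
Reagents that add atoms: N-iodosuccinimide, O=C1CCC(=O)N1I
Why: Second electrophilic halogenation at the only free carbon of ring A (C6), still activated by three oxygen substituents; the rings B are far less electron-rich.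

Step 8
Reactants: 11 8-bromo-6-iodo-5,7,3',4'-tetra-O-benzylcatechin
Product: 13 8-bromo-6-formyl-5,7,3',4'-tetra-O-benzylcatechin, via C6 arylmagnesium chloride 3-O-magnesium alkoxide 12 (not isolated)
Conditions: iPrMgCl·LiCl (2.3 equiv), THF, −20 → 0 °C; DMF, 0 °C → rt; aq NH4Cl
Reagents that add atoms: N,N-dimethylformamide, CN(C)C=O
Why: After deprotonation of the 3-hydroxyl, iodine–magnesium exchange takes place at C6, helped by the two ortho alkoxy groups, while an electron-rich aryl bromide does not exchange at this temperature; the Grignard reagent is formylated by DMF (Bouveault aldehyde synthesis).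

Step 9
Reactants: 13 8-bromo-6-formyl-5,7,3',4'-tetra-O-benzylcatechin; 14 3',4'-bis(benzyloxy)acetophenone
Product: 15 (E)-1-[3,4-bis(benzyloxy)phenyl]-3-(8-bromo-5,7,3',4'-tetra-O-benzylcatechin-6-yl)prop-2-en-1-one
Conditions: KOH (aq), EtOH/THF, rt → 40 °C
Reagents that add atoms: none
Why: Claisen–Schmidt condensation; the aldehyde cannot enolise and the aldol product dehydrates to the conjugated (E)-enone under thermodynamic control.

Step 10
Reactants: 15 catechin 6-enone; 7 [4-(benzyloxy)-5-bromo-2-hydroxyphenyl]boronic acid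
Product: 17 8-bromo-5,7,3',4'-tetra-O-benzylcatechin carrying at C6 a 7-(benzyloxy)-2-[3,4-bis(benzyloxy)phenyl]-6-bromo-4H-chromen-4-yl group (H-4 β), via hydroxy ketone Michael adduct 16 (not isolated)
Conditions: [RhCl(C2H4)2]2 (5 mol %), (R,R)-2,5-diphenylbicyclo[2.2.2]octa-2,5-diene (11 mol %), 7 (3 equiv), KOH, dioxane/H2O 10:1, 50 °C; then TsOH·H2O (cat.), MgSO4, toluene, 40 °C
Reagents that add atoms: none
Why: Rhodium-catalysed asymmetric 1,4-addition of a 2-hydroxyarylboronic acid (Hayashi–Miyaura reaction) sets C4 of the future middle unit by catalyst control (aryl to the Re face of the β-carbon). Acid-catalysed hemiketal formation and dehydration then close ring C as the 4H-chromene. Aryl bromides and the free 3-hydroxyl are inert to aryl complexes of monovalent rhodium under these conditions.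

Step 11
Reactants: 17 mono(4H-chromene)
Product: 19 6-bromo-7,3',4'-tri-O-benzylfisetinidol-(4α→6)-8-bromo-5,7,3',4'-tetra-O-benzylcatechin (both 3-hydroxyls free), via C3 borane adduct 18 (not isolated)
Conditions: BH3·SMe2 (excess), THF, 0 °C → rt; NaBO3·4H2O, THF/H2O, rt
Reagents that add atoms: sodium perborate, [Na+].[O-]OB=O
Why: Hydroboration–oxidation of the enol ether: boron goes to C3 (β to oxygen, away from the 2-aryl carbon) on the face anti to the C4 aryl group and hydrogen is delivered syn to C2. Oxidation with retention then gives the (2R,3S) 2,3-trans-3,4-trans flavan-3-ol; the free catechin hydroxyl only consumes borane.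

Step 12
Reactants: 19 dibromo diol
Product: 20 6-bromo-3,7,3',4'-tetra-O-benzylfisetinidol-(4α→6)-8-bromo-3,5,7,3',4'-penta-O-benzylcatechin
Conditions: NaH, BnBr, Bu4NI (cat.), DMF, 0 °C → rt
Reagents that add atoms: benzyl bromide, BrCc1ccccc1
Why: Twofold Williamson etherification of both secondary alkoxides; the substrate has no base-labile group and no C–H acidic enough for NaH.

Step 13
Reactants: 20 nona-O-benzyl dibromide
Product: 22 6-formyl-3,7,3',4'-tetra-O-benzylfisetinidol-(4α→6)-8-formyl-3,5,7,3',4'-penta-O-benzylcatechin, via dilithio species 21 (not isolated)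
Conditions: t-BuLi (4.4 equiv), THF, −78 °C; DMF, −78 → 0 °C; aq NH4Cl
Reagents that add atoms: N,N-dimethylformamide, CN(C)C=O
Why: Twofold bromine–lithium exchange (two equivalents of t-BuLi per bromide, the second destroying t-BuBr) is faster at −78 °C than deprotonation of benzyl ethers, and the ortho alkoxy groups stabilise both aryllithiums; DMF formylates them.

Step 14
Reactants: 22 dialdehyde; 14 3',4'-bis(benzyloxy)acetophenone (2 equiv are incorporated, one per formyl group)
Product: 23 bis-enone: 22 with each formyl group replaced by an (E)-3-[3,4-bis(benzyloxy)phenyl]-3-oxoprop-1-enyl group (at C6 of the fisetinidol unit and at C8 of catechin)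
Conditions: 14 (3 equiv), KOH (aq), EtOH/THF, 40 °C
Reagents that add atoms: 3',4'-bis(benzyloxy)acetophenone (second molecule of 14), CC(=O)c1ccc(OCc2ccccc2)c(OCc2ccccc2)c1
Why: Twofold Claisen–Schmidt condensation as in step 9, one molecule of 14 per aldehyde; both aldehydes are non-enolisable and the (E)-enones are the thermodynamic products.

Step 15
Reactants: 23 bis-enone; 4 [4-(benzyloxy)-2-hydroxyphenyl]boronic acid (2 equiv are incorporated, one per enone arm)
Product: 25 bis(4H-chromene): the nona-O-benzyl fisetinidol-(4α→6)-catechin core carrying at C6 of the fisetinidol unit and at C8 of catechin a 7-(benzyloxy)-2-[3,4-bis(benzyloxy)phenyl]-4H-chromen-4-yl group (each H-4 β), via bis(hydroxy ketone) 24 (not isolated)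
Conditions: [RhCl(C2H4)2]2 (10 mol %), (R,R)-2,5-diphenylbicyclo[2.2.2]octa-2,5-diene (22 mol %), 4 (6 equiv), KOH, dioxane/H2O 10:1, 50 °C, portionwise addition of 4; then TsOH·H2O (cat.), MgSO4, toluene, 40 °C
Reagents that add atoms: [4-(benzyloxy)-2-hydroxyphenyl]boronic acid (second molecule of 4), OB(O)c1ccc(OCc2ccccc2)cc1O
Why: Two molecules of 4 are consumed, one per enone arm: transmetalation of 4 to the hydroxo–rhodium diene complex gives an aryl complex of monovalent rhodium, which inserts the enone C=C bond to form C4–C4a and an oxa-π-allyl rhodium enolate, and water protonates the enolate, releasing the β,β-diaryl ketone and the rhodium hydroxide. The closest known reaction type is the Hayashi–Miyaura asymmetric 1,4-addition of 2-hydroxyarylboronic acids to chalcones followed by cyclodehydration to 2,4-diaryl-4H-chromenes. Each ring C then closes by 6-exo-trig addition of the phenolic oxygen to the ketone carbonyl and acid-catalysed loss of water from the hemiketal to the conjugated enol ether, forming O1–C2. Each of the two new C4 stereocentres is set by the chiral diene, which exposes the Re face of the β-carbon of the s-cis enone to the migrating aryl group. Both sites need the same sense, so one ligand enantiomer serves both, and the existing stereocentres lie four or more bonds away and should not oppose it. The step needs 1,4- over 1,2-addition, which the insertion/enolate pathway provides, and full conversion at both arms, which excess 4 added in portions secures against protodeboronation. Compound 23 holds no halide or aldehyde that could divert the aryl-rhodium species, and the benzyl ethers and flavan rings are inert to the basic and then mildly acidic medium.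

Step 16
Reactants: 25 bis(4H-chromene)
Product: 27 7,3',4'-tri-O-benzylfisetinidol-(4α→6)-3,7,3',4'-tetra-O-benzylfisetinidol-(4α→6)-[7,3',4'-tri-O-benzylfisetinidol-(4α→8)]-3,5,7,3',4'-penta-O-benzylcatechin (3-hydroxyls of the two terminal units free), via bis(C3 borane) adduct 26 (not isolated)
Conditions: BH3·SMe2 (excess), THF, 0 °C → rt; NaBO3·4H2O, THF/H2O, rt
Reagents that add atoms: sodium perborate, [Na+].[O-]OB=O
Why: Twofold hydroboration–oxidation of the enol ethers as in step 11: in each ring boron adds to C3 anti to the C4 aryl group and hydrogen syn to C2, so the four new centres (2R,3S twice) follow from the two C4 centres; perborate oxidises with retention under mild conditions.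

Step 17
Reactants: 27 pentadeca-O-benzyl tetramer
Product: 28 fisetinidol-(4α→6)-fisetinidol-(4α→6)-[fisetinidol-(4α→8)]-catechin (CNP0263622.1)
Conditions: H2 (1 atm), Pd(OH)2/C, degassed THF/MeOH/H2O, rt
Reagents that add atoms: none
Why: Hydrogenolysis of all fifteen benzyl ethers under neutral conditions; aryl-substituted interflavan C–C bonds and the benzylic C2–O1 bonds of flavans are not cleaved under these conditions, and exclusion of air protects the free polyphenol.

## Compound list

1 | 3-(benzyloxy)phenol | Oc1cccc(OCc2ccccc2)c1 | starting material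
2 | 5-(benzyloxy)-2-iodophenol | Oc1cc(OCc2ccccc2)ccc1I | intermediate
3 | lithium 5-(benzyloxy)-2-lithiophenolate | [Li]Oc1cc(OCc2ccccc2)ccc1[Li] | intermediate
4 | [4-(benzyloxy)-2-hydroxyphenyl]boronic acid | OB(O)c1ccc(OCc2ccccc2)cc1O | intermediate
5 | 5-(benzyloxy)-4-bromo-2-iodophenol | Oc1cc(OCc2ccccc2)c(Br)cc1I | intermediate
6 | lithium 5-(benzyloxy)-4-bromo-2-lithiophenolate | [Li]Oc1cc(OCc2ccccc2)c(Br)cc1[Li] | intermediate
7 | [4-(benzyloxy)-5-bromo-2-hydroxyphenyl]boronic acid | OB(O)c1cc(Br)c(OCc2ccccc2)cc1O | intermediate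
8 | (+)-catechin, (2R,3S) | Oc1cc(O)c2c(c1)O[C@H](c1ccc(O)c(O)c1)[C@@H](O)C2 | starting material
9 | 5,7,3',4'-tetra-O-benzylcatechin (3-OH free) | c9ccccc9COc1cc(OCc9ccccc9)c2c(c1)O[C@H](c1ccc(OCc9ccccc9)c(OCc9ccccc9)c1)[C@@H](O)C2 | intermediate
10 | 8-bromo-5,7,3',4'-tetra-O-benzylcatechin | Brc1c(OCc9ccccc9)cc(OCc9ccccc9)c2c1O[C@H](c1ccc(OCc9ccccc9)c(OCc9ccccc9)c1)[C@@H](O)C2 | intermediate
11 | 8-bromo-6-iodo-5,7,3',4'-tetra-O-benzylcatechin | Ic1c(OCc9ccccc9)c2c(c(Br)c1OCc9ccccc9)O[C@H](c1ccc(OCc9ccccc9)c(OCc9ccccc9)c1)[C@@H](O)C2 | intermediate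
12 | 8-bromo-6-(chloromagnesio)-5,7,3',4'-tetra-O-benzylcatechin, 3-O-magnesium chloride alkoxide | Cl[Mg]c1c(OCc9ccccc9)c2c(c(Br)c1OCc9ccccc9)O[C@H](c1ccc(OCc9ccccc9)c(OCc9ccccc9)c1)[C@@H](O[Mg]Cl)C2 | intermediate
13 | 8-bromo-6-formyl-5,7,3',4'-tetra-O-benzylcatechin | O=Cc1c(OCc9ccccc9)c2c(c(Br)c1OCc9ccccc9)O[C@H](c1ccc(OCc9ccccc9)c(OCc9ccccc9)c1)[C@@H](O)C2 | intermediate
14 | 3',4'-bis(benzyloxy)acetophenone | CC(=O)c1ccc(OCc2ccccc2)c(OCc2ccccc2)c1 | starting material
15 | (E)-1-[3,4-bis(benzyloxy)phenyl]-3-(8-bromo-5,7,3',4'-tetra-O-benzylcatechin-6-yl)prop-2-en-1-one | O=C(c1ccc(OCc9ccccc9)c(OCc9ccccc9)c1)/C=C/c1c(OCc9ccccc9)c2c(c(Br)c1OCc9ccccc9)O[C@H](c1ccc(OCc9ccccc9)c(OCc9ccccc9)c1)[C@@H](O)C2 | intermediate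
16 | 3-[4-(benzyloxy)-5-bromo-2-hydroxyphenyl]-1-[3,4-bis(benzyloxy)phenyl]-3-(8-bromo-5,7,3',4'-tetra-O-benzylcatechin-6-yl)propan-1-one (C3 configured as C4 of 17) | O=C(c1ccc(OCc9ccccc9)c(OCc9ccccc9)c1)C[C@@H](c1cc(Br)c(OCc9ccccc9)cc1O)c1c(OCc9ccccc9)c2c(c(Br)c1OCc9ccccc9)O[C@H](c1ccc(OCc9ccccc9)c(OCc9ccccc9)c1)[C@@H](O)C2 | intermediate
17 | 8-bromo-5,7,3',4'-tetra-O-benzylcatechin with a 7-(benzyloxy)-2-[3,4-bis(benzyloxy)phenyl]-6-bromo-4H-chromen-4-yl group at C6 (H-4 β) | Brc1cc2c(cc1OCc9ccccc9)OC(c1ccc(OCc9ccccc9)c(OCc9ccccc9)c1)=C[C@@H]2c1c(OCc9ccccc9)c2c(c(Br)c1OCc9ccccc9)O[C@H](c1ccc(OCc9ccccc9)c(OCc9ccccc9)c1)[C@@H](O)C2 | intermediate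
18 | borane adduct of 17: BH2 at C3 (β) of the new ring C, hydrogen at C2 (β), catechin O3 as its O-boryl derivative (alkoxyborane) | Brc1cc2c(cc1OCc9ccccc9)O[C@H](c1ccc(OCc9ccccc9)c(OCc9ccccc9)c1)[C@@H](B)[C@@H]2c1c(OCc9ccccc9)c2c(c(Br)c1OCc9ccccc9)O[C@H](c1ccc(OCc9ccccc9)c(OCc9ccccc9)c1)[C@@H](OB)C2 | intermediate
19 | 6-bromo-7,3',4'-tri-O-benzylfisetinidol-(4α→6)-8-bromo-5,7,3',4'-tetra-O-benzylcatechin (upper unit 2R,3S, 3,4-trans; both 3-OH free) | Brc1cc2c(cc1OCc9ccccc9)O[C@H](c1ccc(OCc9ccccc9)c(OCc9ccccc9)c1)[C@@H](O)[C@@H]2c1c(OCc9ccccc9)c2c(c(Br)c1OCc9ccccc9)O[C@H](c1ccc(OCc9ccccc9)c(OCc9ccccc9)c1)[C@@H](O)C2 | intermediate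
20 | 6-bromo-3,7,3',4'-tetra-O-benzylfisetinidol-(4α→6)-8-bromo-3,5,7,3',4'-penta-O-benzylcatechin | Brc1cc2c(cc1OCc9ccccc9)O[C@H](c1ccc(OCc9ccccc9)c(OCc9ccccc9)c1)[C@@H](OCc9ccccc9)[C@@H]2c1c(OCc9ccccc9)c2c(c(Br)c1OCc9ccccc9)O[C@H](c1ccc(OCc9ccccc9)c(OCc9ccccc9)c1)[C@@H](OCc9ccccc9)C2 | intermediate
21 | dilithio species of 20 (lithium at C6 of the fisetinidol unit and at C8 of catechin) | [Li]c1cc2c(cc1OCc9ccccc9)O[C@H](c1ccc(OCc9ccccc9)c(OCc9ccccc9)c1)[C@@H](OCc9ccccc9)[C@@H]2c1c(OCc9ccccc9)c2c(c([Li])c1OCc9ccccc9)O[C@H](c1ccc(OCc9ccccc9)c(OCc9ccccc9)c1)[C@@H](OCc9ccccc9)C2 | intermediate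
22 | 6-formyl-3,7,3',4'-tetra-O-benzylfisetinidol-(4α→6)-8-formyl-3,5,7,3',4'-penta-O-benzylcatechin | O=Cc1cc2c(cc1OCc9ccccc9)O[C@H](c1ccc(OCc9ccccc9)c(OCc9ccccc9)c1)[C@@H](OCc9ccccc9)[C@@H]2c1c(OCc9ccccc9)c2c(c(C=O)c1OCc9ccccc9)O[C@H](c1ccc(OCc9ccccc9)c(OCc9ccccc9)c1)[C@@H](OCc9ccccc9)C2 | intermediate
23 | bis-enone: 22 with each CHO replaced by (E)-CH=CH–C(=O)–[3,4-bis(benzyloxy)phenyl] | O=C(c1ccc(OCc9ccccc9)c(OCc9ccccc9)c1)/C=C/c1cc2c(cc1OCc9ccccc9)O[C@H](c1ccc(OCc9ccccc9)c(OCc9ccccc9)c1)[C@@H](OCc9ccccc9)[C@@H]2c1c(OCc9ccccc9)c2c(c(/C=C/C(=O)c3ccc(OCc9ccccc9)c(OCc9ccccc9)c3)c1OCc9ccccc9)O[C@H](c1ccc(OCc9ccccc9)c(OCc9ccccc9)c1)[C@@H](OCc9ccccc9)C2 | intermediate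
24 | bis(β,β-diaryl ketone): 23 after addition of a 4-(benzyloxy)-2-hydroxyphenyl group to each β-carbon and hydrogen to each α-carbon (new centres configured as C4 of 25) | O=C(c1ccc(OCc9ccccc9)c(OCc9ccccc9)c1)C[C@@H](c1ccc(OCc9ccccc9)cc1O)c1cc2c(cc1OCc9ccccc9)O[C@H](c1ccc(OCc9ccccc9)c(OCc9ccccc9)c1)[C@@H](OCc9ccccc9)[C@@H]2c1c(OCc9ccccc9)c2c(c([C@@H](CC(=O)c3ccc(OCc9ccccc9)c(OCc9ccccc9)c3)c3ccc(OCc9ccccc9)cc3O)c1OCc9ccccc9)O[C@H](c1ccc(OCc9ccccc9)c(OCc9ccccc9)c1)[C@@H](OCc9ccccc9)C2 | intermediate
25 | bis(4H-chromene): 7-(benzyloxy)-2-[3,4-bis(benzyloxy)phenyl]-4H-chromen-4-yl groups (H-4 β) at C6 of the fisetinidol unit and at C8 of catechin of the nona-O-benzyl dimer core | c9ccccc9COc1ccc2c(c1)OC(c1ccc(OCc9ccccc9)c(OCc9ccccc9)c1)=C[C@@H]2c1cc2c(cc1OCc9ccccc9)O[C@H](c1ccc(OCc9ccccc9)c(OCc9ccccc9)c1)[C@@H](OCc9ccccc9)[C@@H]2c1c(OCc9ccccc9)c2c(c([C@@H]3c4ccc(OCc9ccccc9)cc4OC(c4ccc(OCc9ccccc9)c(OCc9ccccc9)c4)=C3)c1OCc9ccccc9)O[C@H](c1ccc(OCc9ccccc9)c(OCc9ccccc9)c1)[C@@H](OCc9ccccc9)C2 | intermediate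
26 | bis(borane) adduct of 25: BH2 at C3 (β) and hydrogen at C2 (β) of both terminal rings C | c9ccccc9COc1ccc2c(c1)O[C@H](c1ccc(OCc9ccccc9)c(OCc9ccccc9)c1)[C@@H](B)[C@@H]2c1cc2c(cc1OCc9ccccc9)O[C@H](c1ccc(OCc9ccccc9)c(OCc9ccccc9)c1)[C@@H](OCc9ccccc9)[C@@H]2c1c(OCc9ccccc9)c2c(c([C@@H]3c4ccc(OCc9ccccc9)cc4O[C@H](c4ccc(OCc9ccccc9)c(OCc9ccccc9)c4)[C@H]3B)c1OCc9ccccc9)O[C@H](c1ccc(OCc9ccccc9)c(OCc9ccccc9)c1)[C@@H](OCc9ccccc9)C2 | intermediate
27 | pentadeca-O-benzyl tetramer (all units 2R,3S; all interflavan bonds 4α; 3-OH of the two terminal fisetinidol units free) | c9ccccc9COc1ccc2c(c1)O[C@H](c1ccc(OCc9ccccc9)c(OCc9ccccc9)c1)[C@@H](O)[C@@H]2c1cc2c(cc1OCc9ccccc9)O[C@H](c1ccc(OCc9ccccc9)c(OCc9ccccc9)c1)[C@@H](OCc9ccccc9)[C@@H]2c1c(OCc9ccccc9)c2c(c([C@@H]3c4ccc(OCc9ccccc9)cc4O[C@H](c4ccc(OCc9ccccc9)c(OCc9ccccc9)c4)[C@H]3O)c1OCc9ccccc9)O[C@H](c1ccc(OCc9ccccc9)c(OCc9ccccc9)c1)[C@@H](OCc9ccccc9)C2 | intermediate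
28 | fisetinidol-(4α→6)-fisetinidol-(4α→6)-[fisetinidol-(4α→8)]-catechin (CNP0263622.1) | Oc1ccc2c(c1)O[C@H](c1ccc(O)c(O)c1)[C@@H](O)[C@@H]2c1cc2c(cc1O)O[C@H](c1ccc(O)c(O)c1)[C@@H](O)[C@@H]2c1c(O)c2c(c([C@@H]3c4ccc(O)cc4O[C@H](c4ccc(O)c(O)c4)[C@H]3O)c1O)O[C@H](c1ccc(O)c(O)c1)[C@@H](O)C2 | target

## Step count and points of risk

Total step count: 17. Longest linear sequence: 13 steps (steps 5 to 17, from (+)-catechin 8). Boronic acids 4 and 7 are made in two and three steps from 1 and enter at steps 15 and 10.

**Step 15 (key step).** Insertion of the aryl-rhodium species into the hindered, electron-rich enone on catechin C8 may be slow. Protodeboronation of 4 would then use up the reagent and the reaction would stall after one annulation. Facial selectivity at one of the two arms may also be eroded by the chiral core. The fallback forms C3–C4 instead of C4–C4a by organocatalysis. It sets out from dialdehyde 22: addition of two molecules of the dilithio phenolate 3 (made from 2 as in step 2) to the two formyl groups, followed by aqueous NH4Cl work-up, should give the bis(2-hydroxybenzhydrol) F1 (carbinol centres unassigned, since they are lost on ionisation). Ketone 14 is converted through its oxime F2 (NH2OH·HCl, pyridine) into the N-acetyl enamide F3 (iron powder, Ac2O, AcOH). A chiral binaphthol-derived phosphoric acid then ionises F1 to the two ortho-quinone methides and steers F3 to one face of each methide carbon. The resulting bis(2-acetamidochroman) F4 loses acetamide on warming with TsOH and returns to the route at 25.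

**Step 10.** The enone β-carbon sits between two ortho benzyloxy groups, so insertion may be slower still than in step 15, and protodeboronation of 7 may win. The same detour answers it at one site. From aldehyde 13, addition of the dilithio phenolate 6 (made from 5 as in step 4) and aqueous NH4Cl work-up give the 2-hydroxybenzhydrol F5; phosphoric acid-catalysed addition of enamide F3 gives the 2-acetamidochroman F6, which loses acetamide under acid and returns to the route at 17.

**Step 16.** The C3 organoboranes carry the ring oxygen in the β-position and may undergo β-alkoxy elimination with opening of ring C. Facial selectivity may also be lower at the ring attached to catechin C8, where the neighbouring groups crowd both faces. The fallback replaces hydroboration by epoxidation and reduction and sets out from 25. Dimethyldioxirane (acetone/CH2Cl2, −40 °C) should epoxidise both enol ethers anti to the C4 aryl groups to give the bis(2,3-epoxide) F7. iBu2AlH (CH2Cl2, −78 °C) then opens each epoxide at the benzylic ketal carbon C2 and delivers hydride from the oxygen-bound aluminium on the same face, which gives the 2,3-trans-3,4-trans diol and returns to the route at 27.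

**Step 13.** The second bromine–lithium exchange may lag, or one aryllithium may be quenched by proton transfer from a benzylic position, which would leave mono-aldehyde or reduced material. The fallback avoids organolithium reagents and sets out from 20. Twofold Suzuki–Miyaura vinylation (potassium vinyltrifluoroborate, Pd(OAc)2, SPhos, K3PO4, toluene/H2O, 90 °C) gives the divinyl compound F8, and Lemieux–Johnson cleavage (OsO4 cat., NaIO4, 2,6-lutidine, dioxane/H2O) returns to the route at 22.

**Step 4.** Competing bromine–lithium exchange may scramble the halogens, and the electron-rich boronic acid may lose boron during acidic work-up. The fallback sets out from 5. Miyaura borylation (B2pin2, Pd(dppf)Cl2, KOAc, dioxane, 80 °C) exploits the faster oxidative addition of zerovalent palladium to the carbon–iodine bond and gives the pinacol boronate F9. F9 is used in place of 7 in step 10 and so returns to the route at 17.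

## Further compounds

F1 | step 15 | bis(2-hydroxybenzhydrol): 22 with each CHO converted into CH(OH)[4-(benzyloxy)-2-hydroxyphenyl] | OC(c1ccc(OCc9ccccc9)cc1O)c1cc2c(cc1OCc9ccccc9)O[C@H](c1ccc(OCc9ccccc9)c(OCc9ccccc9)c1)[C@@H](OCc9ccccc9)[C@@H]2c1c(OCc9ccccc9)c2c(c(C(O)c3ccc(OCc9ccccc9)cc3O)c1OCc9ccccc9)O[C@H](c1ccc(OCc9ccccc9)c(OCc9ccccc9)c1)[C@@H](OCc9ccccc9)C2
F2 | step 15 | 3',4'-bis(benzyloxy)acetophenone oxime | CC(=NO)c1ccc(OCc2ccccc2)c(OCc2ccccc2)c1
F3 | step 15 | N-{1-[3,4-bis(benzyloxy)phenyl]ethenyl}acetamide | C=C(NC(C)=O)c1ccc(OCc2ccccc2)c(OCc2ccccc2)c1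
F4 | step 15 | bis(2-acetamidochroman): 25 with acetamide added across each C2=C3 bond (NHAc at C2) | c9ccccc9COc1ccc2c(c1)OC(NC(C)=O)(c1ccc(OCc9ccccc9)c(OCc9ccccc9)c1)C[C@@H]2c1cc2c(cc1OCc9ccccc9)O[C@H](c1ccc(OCc9ccccc9)c(OCc9ccccc9)c1)[C@@H](OCc9ccccc9)[C@@H]2c1c(OCc9ccccc9)c2c(c([C@@H]3c4ccc(OCc9ccccc9)cc4OC(NC(C)=O)(c4ccc(OCc9ccccc9)c(OCc9ccccc9)c4)C3)c1OCc9ccccc9)O[C@H](c1ccc(OCc9ccccc9)c(OCc9ccccc9)c1)[C@@H](OCc9ccccc9)C2
F5 | step 10 | 2-hydroxybenzhydrol: 13 with CHO converted into CH(OH)[4-(benzyloxy)-5-bromo-2-hydroxyphenyl] | OC(c1cc(Br)c(OCc9ccccc9)cc1O)c1c(OCc9ccccc9)c2c(c(Br)c1OCc9ccccc9)O[C@H](c1ccc(OCc9ccccc9)c(OCc9ccccc9)c1)[C@@H](O)C2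
F6 | step 10 | 2-acetamidochroman: 17 with acetamide added across C2=C3 (NHAc at C2) | Brc1cc2c(cc1OCc9ccccc9)OC(NC(C)=O)(c1ccc(OCc9ccccc9)c(OCc9ccccc9)c1)C[C@@H]2c1c(OCc9ccccc9)c2c(c(Br)c1OCc9ccccc9)O[C@H](c1ccc(OCc9ccccc9)c(OCc9ccccc9)c1)[C@@H](O)C2
F7 | step 16 | bis(2,3-epoxide) of 25 (both epoxide oxygens β, anti to the C4 aryl groups) | c9ccccc9COc1ccc2c(c1)O[C@@]3(c1ccc(OCc9ccccc9)c(OCc9ccccc9)c1)O[C@H]3[C@@H]2c1cc2c(cc1OCc9ccccc9)O[C@H](c1ccc(OCc9ccccc9)c(OCc9ccccc9)c1)[C@@H](OCc9ccccc9)[C@@H]2c1c(OCc9ccccc9)c2c(c([C@@H]3c4ccc(OCc9ccccc9)cc4O[C@@]5(c4ccc(OCc9ccccc9)c(OCc9ccccc9)c4)O[C@H]53)c1OCc9ccccc9)O[C@H](c1ccc(OCc9ccccc9)c(OCc9ccccc9)c1)[C@@H](OCc9ccccc9)C2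
F8 | step 13 | divinyl compound: 20 with both bromines replaced by vinyl | C=Cc1cc2c(cc1OCc9ccccc9)O[C@H](c1ccc(OCc9ccccc9)c(OCc9ccccc9)c1)[C@@H](OCc9ccccc9)[C@@H]2c1c(OCc9ccccc9)c2c(c(C=C)c1OCc9ccccc9)O[C@H](c1ccc(OCc9ccccc9)c(OCc9ccccc9)c1)[C@@H](OCc9ccccc9)C2
F9 | step 4 | 5-(benzyloxy)-4-bromo-2-(4,4,5,5-tetramethyl-1,3,2-dioxaborolan-2-yl)phenol | CC1(C)OB(OC1(C)C)c1cc(Br)c(OCc2ccccc2)cc1O
A1 | alternative 1 | tris(2-hydroxybenzhydrol) on penta-O-benzylcatechin (carbinols at the three future C4 atoms; precursor also of alternative 3) | OC(c1ccc(OCc9ccccc9)cc1O)c1cc(C(O)c2c(OCc9ccccc9)c3c(c(C(O)c4ccc(OCc9ccccc9)cc4O)c2OCc9ccccc9)O[C@H](c2ccc(OCc9ccccc9)c(OCc9ccccc9)c2)[C@@H](OCc9ccccc9)C3)c(O)cc1OCc9ccccc9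
A2 | alternative 1 | diethyl (E)-3,4-bis(benzyloxy)styrylboronate | CCOB(OCC)/C=C/c1ccc(OCc2ccccc2)c(OCc2ccccc2)c1
A3 | alternative 1 | tris[(E)-styryl] triphenol with three diaryl methine centres | c1cc(OCc9ccccc9)c(OCc9ccccc9)cc1/C=C/[C@@H](c1ccc(OCc9ccccc9)cc1O)c1cc([C@H](/C=C/c2ccc(OCc9ccccc9)c(OCc9ccccc9)c2)c2c(OCc9ccccc9)c3c(c([C@@H](/C=C/c4ccc(OCc9ccccc9)c(OCc9ccccc9)c4)c4ccc(OCc9ccccc9)cc4O)c2OCc9ccccc9)O[C@H](c2ccc(OCc9ccccc9)c(OCc9ccccc9)c2)[C@@H](OCc9ccccc9)C3)c(O)cc1OCc9ccccc9
A4 | alternative 2 | tris(4-aryl-2H-chromene) (three flav-3-ene units, each with its 2-aryl group α as in the target) on penta-O-benzylcatechin | c9ccccc9COc1ccc2c(c1)O[C@H](c1ccc(OCc9ccccc9)c(OCc9ccccc9)c1)C=C2c1cc2c(cc1OCc9ccccc9)O[C@H](c1ccc(OCc9ccccc9)c(OCc9ccccc9)c1)C=C2c1c(OCc9ccccc9)c2c(c(C3c4ccc(OCc9ccccc9)cc4O[C@H](c4ccc(OCc9ccccc9)c(OCc9ccccc9)c4)C=3)c1OCc9ccccc9)O[C@H](c1ccc(OCc9ccccc9)c(OCc9ccccc9)c1)[C@@H](OCc9ccccc9)C2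
A5 | alternative 2 | tetradeca-O-benzyl tetramer with three free 3-hydroxyls | c9ccccc9COc1ccc2c(c1)O[C@H](c1ccc(OCc9ccccc9)c(OCc9ccccc9)c1)[C@@H](O)[C@@H]2c1cc2c(cc1OCc9ccccc9)O[C@H](c1ccc(OCc9ccccc9)c(OCc9ccccc9)c1)[C@@H](O)[C@@H]2c1c(OCc9ccccc9)c2c(c([C@@H]3c4ccc(OCc9ccccc9)cc4O[C@H](c4ccc(OCc9ccccc9)c(OCc9ccccc9)c4)[C@H]3O)c1OCc9ccccc9)O[C@H](c1ccc(OCc9ccccc9)c(OCc9ccccc9)c1)[C@@H](OCc9ccccc9)C2
A6 | alternative 3 | (E)-3,4-bis(benzyloxy)styryl acetate | CC(=O)O/C=C/c1ccc(OCc2ccccc2)c(OCc2ccccc2)c1
A7 | alternative 3 | tetradeca-O-benzyl tetramer 3-O-acetylated on the three fisetinidol units | c9ccccc9COc1ccc2c(c1)O[C@H](c1ccc(OCc9ccccc9)c(OCc9ccccc9)c1)[C@@H](OC(C)=O)[C@@H]2c1cc2c(cc1OCc9ccccc9)O[C@H](c1ccc(OCc9ccccc9)c(OCc9ccccc9)c1)[C@@H](OC(C)=O)[C@@H]2c1c(OCc9ccccc9)c2c(c([C@@H]3c4ccc(OCc9ccccc9)cc4O[C@H](c4ccc(OCc9ccccc9)c(OCc9ccccc9)c4)[C@H]3OC(C)=O)c1OCc9ccccc9)O[C@H](c1ccc(OCc9ccccc9)c(OCc9ccccc9)c1)[C@@H](OCc9ccccc9)C2
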